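**Plan**

Ring A carries the carbonyl at C1, OH at C2, OMe at C4 and the propyl chain at C5; ring B sits on the carbonyl carbon and ring C on the terminal (gamma) carbon of the chain.
Retrosynthesis: with the three phenols masked as benzyl ethers, the C(=O)–ring B bond and the C(gamma)–ring C bond are cut together. Rings B and C are the same 4-oxygenated phenyl group, so both cuts lead to one arylzinc reagent and one ring A core bearing an acid chloride and a primary bromide.
The core is cut further at C5–C(alpha) (allyl Suzuki coupling) and C5–Br (bromination para to the phenol), back to methyl 2-hydroxy-4-methoxybenzoate.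
Forward: ring A is elaborated first (bromination, benzylation, allylation, hydroboration, Appel bromination, ester cleavage, acid chloride), rings B and C are then attached in one double Negishi coupling, and hydrogenolysis frees the three phenols.
No ring is formed in the route and the target has no stereocentre, so no stereocontrol is needed.

Key step: step 9

**Route**

Step 1
Reactants: 1 methyl 2-hydroxy-4-methoxybenzoate
Product: 2 methyl 5-bromo-2-hydroxy-4-methoxybenzoate
Conditions: NBS (1.0 equiv), MeCN, 0 °C to rt
Reagents that add atoms: N-bromosuccinimide, O=C1CCC(=O)N1Br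
Why: Electrophilic aromatic bromination should occur at C5, which is para to the free hydroxyl and ortho to the methoxy group, because the only other activated site (C3) is flanked by both oxygen substituents.

Step 2
Reactants: 2 methyl 5-bromo-2-hydroxy-4-methoxybenzoate
Product: 3 methyl 2-(benzyloxy)-5-bromo-4-methoxybenzoate
Conditions: BnBr, K2CO3, DMF, 60 °C
Reagents that add atoms: benzyl bromide, BrCc1ccccc1
Why: Williamson ether synthesis of the potassium phenoxide with benzyl bromide in DMF should proceed cleanly, the methyl ester and the aryl bromide being inert.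

Step 3
Reactants: 3 methyl 2-(benzyloxy)-5-bromo-4-methoxybenzoate; 4 allylboronic acid pinacol ester
Product: 5 methyl 5-allyl-2-(benzyloxy)-4-methoxybenzoate
Conditions: PdCl2(dppf) (5 mol%), CsF (3 equiv), THF, 65 °C
Reagents that add atoms: none
Why: Suzuki–Miyaura coupling, in which fluoride activates the allyl boronate for transmetalation to the arylpalladium bromide, should give the allylarene, and anhydrous CsF spares the ester and limits migration of the double bond into conjugation.

Step 4
Reactants: 5 methyl 5-allyl-2-(benzyloxy)-4-methoxybenzoate
Product: 7 methyl 2-(benzyloxy)-5-(3-hydroxypropyl)-4-methoxybenzoate, via B-alkyl-9-BBN adduct 6 (not isolated)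
Conditions: 9-BBN (1.3 equiv), THF, 0 °C to rt; then NaBO3·4H2O, H2O, rt
Reagents that add atoms: sodium perborate (tetrahydrate, hydrate water omitted), [Na+].[Na+].O[B-]1(O)OO[B-](O)(O)OO1
Why: Hydroboration–oxidation with the bulky 9-BBN should place boron on the terminal carbon and leave the ester untouched, and perborate oxidises the C–B bond under conditions too mild to saponify the ester.

Step 5
Reactants: 7 methyl 2-(benzyloxy)-5-(3-hydroxypropyl)-4-methoxybenzoate
Product: 8 methyl 2-(benzyloxy)-5-(3-bromopropyl)-4-methoxybenzoate
Conditions: CBr4, PPh3, CH2Cl2, 0 °C to rt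
Reagents that add atoms: carbon tetrabromide, BrC(Br)(Br)Br
Why: In the Appel reaction the alkoxyphosphonium ion is displaced by bromide at the primary carbon under neutral conditions that spare the ester and both ethers.

Step 6
Reactants: 8 methyl 2-(benzyloxy)-5-(3-bromopropyl)-4-methoxybenzoate
Product: 10 2-(benzyloxy)-5-(3-bromopropyl)-4-methoxybenzoic acid, via trimethylstannyl ester 9 (not isolated)
Conditions: Me3SnOH (5 equiv), ClCH2CH2Cl, 80 °C; then 1 M HCl work-up
Reagents that add atoms: trimethyltin hydroxide, C[Sn](C)(C)O
Why: Ester hydrolysis with trimethyltin hydroxide delivers oxygen to the ester carbonyl under near-neutral conditions, and since the reagent is a poor nucleophile at sp3 carbon (the chloroalkane solvent itself survives it) the primary bromide should be retained where aqueous hydroxide could displace it.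

Step 7
Reactants: 10 2-(benzyloxy)-5-(3-bromopropyl)-4-methoxybenzoic acid
Product: 11 2-(benzyloxy)-5-(3-bromopropyl)-4-methoxybenzoyl chloride
Conditions: (COCl)2, DMF (cat.), CH2Cl2, 0 °C to rt; concentrated, azeotroped with toluene, used crude
Reagents that add atoms: oxalyl chloride, ClC(=O)C(Cl)=O
Why: Acid chloride formation through the chloroiminium (Vilsmeier-type) catalyst gives only volatile by-products, so the crude chloride can be taken on directly, and the alkyl bromide and the ethers do not react.

Step 8
Reactants: 12 1-(benzyloxy)-4-bromobenzene
Product: 14 [4-(benzyloxy)phenyl]zinc bromide, via arylmagnesium bromide 13 (not isolated)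
Conditions: Mg turnings, LiCl, THF, rt to 40 °C; then ZnBr2 (1.1 equiv), THF, 0 °C to rt; used as a titrated solution
Reagents that add atoms: zinc dibromide, Br[Zn]Br
Why: Grignard formation followed by transmetalation to zinc is routine for this aryl bromide, and the slight excess of ZnBr2 ensures that no arylmagnesium species remains to attack the ketone in the next step.

Step 9
Reactants: 11 2-(benzyloxy)-5-(3-bromopropyl)-4-methoxybenzoyl chloride; 14 [4-(benzyloxy)phenyl]zinc bromide (2.6 equiv)
Product: 16 [2-(benzyloxy)-5-{3-[4-(benzyloxy)phenyl]propyl}-4-methoxyphenyl][4-(benzyloxy)phenyl]methanone, via bromo ketone 15 (not isolated)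
Conditions: PdCl2(IPr)(3-chloropyridine) (4 mol%; IPr = 1,3-bis(2,6-diisopropylphenyl)imidazol-2-ylidene), THF, 0 °C to rt; then DMI added, 50 °C
Reagents that add atoms: none
Why: The arylzinc reagent reduces the divalent palladium precatalyst to a zerovalent Pd(IPr) species, which inserts fastest into the acyl C–Cl bond, and transmetalation from 14 followed by reductive elimination should give bromo ketone 15 at or below room temperature. On warming in the more polar THF/DMI mixture the same zerovalent palladium carbene species adds oxidatively to the primary C–Br bond, and a second transmetalation and reductive elimination place the second aryl group on the terminal carbon of the chain. The closest known reactions are the Negishi acylation of acid chlorides and the carbene-ligated palladium Negishi coupling of unactivated primary alkyl bromides with arylzinc halides, here run one after the other in a single flask with one reagent and one catalyst. No ring is closed and no stereocentre is formed. The step needs chemoselectivity against addition to the new diaryl ketone and against beta-hydride elimination of the alkylpalladium intermediate. The first is secured by the low carbonyl reactivity of arylzinc halides and the electron-rich, doubly alkoxy-substituted ketone, the second by the bulky IPr ligand, which speeds reductive elimination.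

Step 10
Reactants: 16 [2-(benzyloxy)-5-{3-[4-(benzyloxy)phenyl]propyl}-4-methoxyphenyl][4-(benzyloxy)phenyl]methanone
Product: 17 (4-hydroxyphenyl){2-hydroxy-5-[3-(4-hydroxyphenyl)propyl]-4-methoxyphenyl}methanone (CNP0209225.0)
Conditions: H2 (1 atm), Pd/C (10 wt% palladium on carbon), EtOAc, rt
Reagents that add atoms: none
Why: Catalytic hydrogenolysis should cleave the three benzyl aryl ethers much faster than it reduces the electron-rich, hydrogen-bonded diaryl ketone in a neutral aprotic solvent at atmospheric pressure.

**Compound list**

1 | methyl 2-hydroxy-4-methoxybenzoate | COC(=O)c1ccc(OC)cc1O | starting material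
2 | methyl 5-bromo-2-hydroxy-4-methoxybenzoate | COC(=O)c1cc(Br)c(OC)cc1O | intermediate
3 | methyl 2-(benzyloxy)-5-bromo-4-methoxybenzoate | COC(=O)c1cc(Br)c(OC)cc1OCc1ccccc1 | intermediate
4 | allylboronic acid pinacol ester | C=CCB1OC(C)(C)C(C)(C)O1 | starting material
5 | methyl 5-allyl-2-(benzyloxy)-4-methoxybenzoate | COC(=O)c1cc(CC=C)c(OC)cc1OCc1ccccc1 | intermediate
6 | methyl 2-(benzyloxy)-5-[3-(9-borabicyclo[3.3.1]nonan-9-yl)propyl]-4-methoxybenzoate | COC(=O)c1cc(CCCB2C3CCCC2CCC3)c(OC)cc1OCc1ccccc1 | intermediate (not isolated)
7 | methyl 2-(benzyloxy)-5-(3-hydroxypropyl)-4-methoxybenzoate | COC(=O)c1cc(CCCO)c(OC)cc1OCc1ccccc1 | intermediate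
8 | methyl 2-(benzyloxy)-5-(3-bromopropyl)-4-methoxybenzoate | COC(=O)c1cc(CCCBr)c(OC)cc1OCc1ccccc1 | intermediate
9 | trimethylstannyl 2-(benzyloxy)-5-(3-bromopropyl)-4-methoxybenzoate | C[Sn](C)(C)OC(=O)c1cc(CCCBr)c(OC)cc1OCc1ccccc1 | intermediate (not isolated)
10 | 2-(benzyloxy)-5-(3-bromopropyl)-4-methoxybenzoic acid | OC(=O)c1cc(CCCBr)c(OC)cc1OCc1ccccc1 | intermediate
11 | 2-(benzyloxy)-5-(3-bromopropyl)-4-methoxybenzoyl chloride | COc1cc(OCc2ccccc2)c(C(=O)Cl)cc1CCCBr | intermediate
12 | 1-(benzyloxy)-4-bromobenzene | Brc1ccc(OCc2ccccc2)cc1 | starting material
13 | [4-(benzyloxy)phenyl]magnesium bromide | Br[Mg]c1ccc(OCc2ccccc2)cc1 | intermediate (not isolated)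
14 | [4-(benzyloxy)phenyl]zinc bromide | Br[Zn]c1ccc(OCc2ccccc2)cc1 | intermediate
15 | [2-(benzyloxy)-5-(3-bromopropyl)-4-methoxyphenyl][4-(benzyloxy)phenyl]methanone | COc1cc(OCc2ccccc2)c(C(=O)c2ccc(OCc3ccccc3)cc2)cc1CCCBr | intermediate (not isolated)
16 | [2-(benzyloxy)-5-{3-[4-(benzyloxy)phenyl]propyl}-4-methoxyphenyl][4-(benzyloxy)phenyl]methanone | COc1cc(OCc2ccccc2)c(C(=O)c2ccc(OCc3ccccc3)cc2)cc1CCCc1ccc(OCc2ccccc2)cc1 | intermediate
17 | (4-hydroxyphenyl){2-hydroxy-5-[3-(4-hydroxyphenyl)propyl]-4-methoxyphenyl}methanone | COc1cc(O)c(C(=O)c2ccc(O)cc2)cc1CCCc1ccc(O)cc1 | target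

**Step count and risks**

Total step count: 10. Longest linear sequence: 9 steps (steps 1 to 7, then 9 and 10); step 8 is a one-step side branch.

Steps most likely to fail:

1. Step 9. The slower coupling at the primary bromide may stall after the acylation, or the alkylpalladium intermediate may undergo beta-hydride elimination or hydrodehalogenation, so that the chain is not capped. The fallback sets out from acid chloride 11 and separates the two bond formations. Acylation with 1.1 equiv of 14 under Pd(PPh3)4 in THF at 0 °C, where phosphine-ligated zerovalent palladium leaves the alkyl bromide untouched, should allow bromo ketone 15 to be isolated. Zinc insertion into its C–Br bond (Zn dust, LiCl, THF, 50 °C) would give {3-[4-(benzyloxy)-5-[4-(benzyloxy)benzoyl]-2-methoxyphenyl]propyl}zinc bromide F1. A polarity-reversed Negishi coupling of F1 with aryl bromide 12 (Pd(OAc)2, SPhos, THF, rt to 50 °C) comes back to the route at 16.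

2. Step 6. The hindered, electron-rich ester may hydrolyse slowly, and during long heating the primary bromide may be displaced by hydroxide or by the carboxylate. The fallback sets out from bromo ester 8 and reaches the acid through oxidation states instead of hydrolysis. Reduction with i-Bu2AlH (CH2Cl2, −78 °C) would give [2-(benzyloxy)-5-(3-bromopropyl)-4-methoxyphenyl]methanol F2. Oxidation with MnO2 (CH2Cl2, rt) would give 2-(benzyloxy)-5-(3-bromopropyl)-4-methoxybenzaldehyde F3. Pinnick oxidation (NaClO2, NaH2PO4, 2-methyl-2-butene, t-BuOH/H2O) comes back to the route at acid 10. None of these reagents attacks a primary alkyl bromide.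

3. Step 10. The diaryl ketone may be over-reduced to the benzhydrol or the diarylmethane while the last benzyl ether is being cleaved. The fallback sets out from 16 and gives up reductive cleavage altogether. Lewis-acid debenzylation with BCl3 and pentamethylbenzene as cation scavenger (CH2Cl2, −78 °C) should remove the three benzyl groups while the C4 methyl ether, which is not chelated to the carbonyl, and the ketone stay intact. It comes back to the route at 17 and forms no compound outside the list (entry F0).

Further compounds
F1 | step 9 | {3-[4-(benzyloxy)-5-[4-(benzyloxy)benzoyl]-2-methoxyphenyl]propyl}zinc bromide | COc1cc(OCc2ccccc2)c(C(=O)c2ccc(OCc3ccccc3)cc2)cc1CCC[Zn]Br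
F2 | step 6 | [2-(benzyloxy)-5-(3-bromopropyl)-4-methoxyphenyl]methanol | COc1cc(OCc2ccccc2)c(CO)cc1CCCBr
F3 | step 6 | 2-(benzyloxy)-5-(3-bromopropyl)-4-methoxybenzaldehyde | COc1cc(OCc2ccccc2)c(C=O)cc1CCCBr
F0 | step 10 | none | none
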